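**Retrosynthetic overview**

1. The target is (2S)-eriodictyol and luteolin joined by one biaryl bond, C-5' (flavanone ring B, ortho to the 4'-OH) to C-6'' (flavone ring A); this bond is the only strategic disconnection.
2. The bond is formed in a light-driven copper coupling of an aryl boronate (flavanone half) with an aryl iodide (flavone half), so both of its carbon atoms are fixed beforehand.
3. Flavone half: luteolin → 7,3',4'-tri-O-benzyl ether → C-6 iodide (directed by the free, chelated 5-OH).
4. Flavanone half: natural (2S)-eriodictyol → C-5' pinacol boronate by iridium C–H borylation; C-2 (S) is bought with eriodictyol and never touched.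
5. No ring is formed: all six rings come intact from the two flavonoids; hydrogenolysis of the benzyl ethers ends the route.

Assumption: natural (2S)-eriodictyol and luteolin are bought as such; unprimed and single-primed locants refer to the flavanone half, double- and triple-primed locants to the flavone half.

**Route**

Step 1
Reactants: 1 luteolin
Product: 2 7,3',4'-tri-O-benzylluteolin
Conditions: BnBr (3.3 equiv), K2CO3 (3.5 equiv), DMF, 25 °C
Reagents that add atoms: benzyl bromide, BrCc1ccccc1
Why: Williamson ether synthesis; the three acidic phenols (7, 3', 4') are benzylated while the 5-OH, hydrogen-bonded to the C-4 carbonyl, stays free.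

Step 2
Reactants: 2 7,3',4'-tri-O-benzylluteolin
Product: 3 6-iodo-7,3',4'-tri-O-benzylluteolin
Conditions: NIS (1.05 equiv), DMF, 0 to 25 °C, dark
Reagents that add atoms: N-iodosuccinimide, O=C1CCC(=O)N1I
Why: Electrophilic aromatic iodination; 5-hydroxy-7-alkoxyflavones are expected to iodinate at C-6, ortho to the free chelated phenol (5-O-alkyl analogues go to C-8), and the benzylated ring B is deactivated by conjugation with the pyranone.

Step 3
Reactants: 4 (2S)-eriodictyol
Product: 7 (2S)-5'-(pinacolboryl)eriodictyol, via tetrakis-O-Bpin eriodictyol 5 (not isolated), via 5'-C-boryl tetrakis-O-Bpin eriodictyol 6 (not isolated)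
Conditions: HBpin (8 equiv), [Ir(OMe)(cod)]2 (3 mol%), 4,4'-di-tert-butyl-2,2'-bipyridine (6 mol%), THF, 25 to 60 °C; then MeOH, 0 °C
Reagents that add atoms: pinacolborane, [H]B1OC(C)(C)C(C)(C)O1
Why: Iridium-catalysed aromatic C–H borylation of the phenols O-borylated in the flask (traceless O–Bpin ortho direction, known for para-substituted phenols); C-6, C-8 and C-2' are each flanked by two substituents and C-6' is next to the bulky C-2 side, so the C-5'–H ortho to the 4'-O–Bpin is borylated, methanol then removes the O–B groups, and the neutral conditions leave the C-2 stereocentre untouched.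

Step 4
Reactants: 7 (2S)-5'-(pinacolboryl)eriodictyol (1.3 equiv); 3 6-iodo-7,3',4'-tri-O-benzylluteolin
Product: 8 (2S)-eriodictyol-(5'→6'')-(7'',3''',4'''-tri-O-benzylluteolin)
Conditions: [Cu(MeCN)4]PF6 (15 mol%), neocuproine (18 mol%), CsF (3 equiv), degassed DMA, 450 nm LEDs, 20 °C
Reagents that add atoms: none
Why: Proposed new method: a photoinduced copper-catalysed Suzuki–Miyaura-type biaryl coupling, in which fluoride-assisted boron-to-copper transmetallation of 7 gives a neocuproine-ligated monovalent aryl-copper species, its visible-light charge-transfer excited state passes one electron to the C–I bond of 3, the C-6'' aryl radical is captured in the solvent cage by the divalent aryl-copper partner, and the trivalent diaryl-copper intermediate reductively eliminates the C5'–C6'' bond; the closest known reaction types are the thermal copper-catalysed Suzuki–Miyaura coupling of aryl boronates with aryl iodides (80–120 °C) and the photoinduced copper-catalysed Ullmann- and Sonogashira-type couplings of aryl halides at room temperature, and here light replaces heat so that the flavanone stereocentre sees only 20 °C and buffered fluoride, while boron and iodine fix both ends of the bond.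

Step 5
Reactants: 8 (2S)-eriodictyol-(5'→6'')-(7'',3''',4'''-tri-O-benzylluteolin)
Product: 9 (2S)-eriodictyol-(5'→6'')-luteolin (target)
Conditions: H2 (1 atm), 10% Pd/C, THF/MeOH, 25 °C
Reagents that add atoms: none
Why: Catalytic hydrogenolysis of the three benzyl ethers under neutral conditions; the flavone enone and the benzylic C2–O1 bond of the flavanone are reduced more slowly and the stereocentre is retained.

**Compound list**

1 | luteolin | O=c1cc(-c2ccc(O)c(O)c2)oc2cc(O)cc(O)c12 | starting material
2 | 7,3',4'-tri-O-benzylluteolin | O=c1cc(-c2ccc(OCc3ccccc3)c(OCc3ccccc3)c2)oc2cc(OCc3ccccc3)cc(O)c12 | intermediate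
3 | 6-iodo-7,3',4'-tri-O-benzylluteolin | O=c1cc(-c2ccc(OCc3ccccc3)c(OCc3ccccc3)c2)oc2cc(OCc3ccccc3)c(I)c(O)c12 | intermediate
4 | (2S)-eriodictyol | O=C1C[C@@H](c2ccc(O)c(O)c2)Oc2cc(O)cc(O)c21 | starting material
5 | (2S)-5,7,3',4'-tetrakis-O-(pinacolboryl)eriodictyol | O=C1C[C@@H](c2ccc(OB3OC(C)(C)C(C)(C)O3)c(OB3OC(C)(C)C(C)(C)O3)c2)Oc2cc(OB3OC(C)(C)C(C)(C)O3)cc(OB3OC(C)(C)C(C)(C)O3)c21 | intermediate
6 | (2S)-5'-(pinacolboryl)-5,7,3',4'-tetrakis-O-(pinacolboryl)eriodictyol | O=C1C[C@@H](c2cc(OB3OC(C)(C)C(C)(C)O3)c(OB3OC(C)(C)C(C)(C)O3)c(B3OC(C)(C)C(C)(C)O3)c2)Oc2cc(OB3OC(C)(C)C(C)(C)O3)cc(OB3OC(C)(C)C(C)(C)O3)c21 | intermediate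
7 | (2S)-5'-(pinacolboryl)eriodictyol | O=C1C[C@@H](c2cc(O)c(O)c(B3OC(C)(C)C(C)(C)O3)c2)Oc2cc(O)cc(O)c21 | intermediate
8 | (2S)-eriodictyol-(5'→6'')-(7'',3''',4'''-tri-O-benzylluteolin) | O=C1C[C@@H](c2cc(O)c(O)c(-c3c(OCc6ccccc6)cc4oc(-c5ccc(OCc6ccccc6)c(OCc6ccccc6)c5)cc(=O)c4c3O)c2)Oc2cc(O)cc(O)c21 | intermediate
9 | (2S)-eriodictyol-(5'→6'')-luteolin | O=C1C[C@@H](c2cc(O)c(O)c(-c3c(O)cc4oc(-c5ccc(O)c(O)c5)cc(=O)c4c3O)c2)Oc2cc(O)cc(O)c21 | target

**Step count**

Total: 5 steps. Longest linear sequence: 4 steps (1 → 2 → 3 → 8 → 9, steps 1, 2, 4, 5).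

**Steps most likely to fail**

Step 4 (the proposed new coupling). Likely failure modes:
- protonolysis of the aryl-copper species by the free phenols, which returns eriodictyol;
- photo-Ullmann C–O coupling of a phenoxide with 3;
- escape of the aryl radical from the cage and hydrogen abstraction, which gives 2;
- slow formation of the tri-ortho-substituted biaryl.

The enantiomeric purity of 8 should be checked by chiral HPLC. The fallback uses known chemistry: a thermal palladium-catalysed Suzuki–Miyaura coupling with a weak base (Pd(OAc)2, SPhos, KF, THF/H2O, 25–40 °C). This is a two-electron cycle through zerovalent and divalent palladium that tolerates free phenols and hindered partners. It sets out from 7 and 3 and comes back to the route at 8; it makes no new compound (F0).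

Step 3 (C–H borylation of unprotected eriodictyol). Likely failure modes:
- borylation at ring A under O–Bpin direction;
- a mixture of C-5' and C-6' products;
- hydroboration of the C-4 ketone;
- protodeboronation of the electron-rich boronate 7 on isolation.

The fallback replaces O-boryl direction by a covalent benzodioxole, whose C–H ortho to the ring oxygen is the established site of iridium borylation. It sets out from 4: 2,2-dimethoxypropane with catalytic TsOH in toluene at 80 °C gives (2S)-eriodictyol 3',4'-acetonide F1. With HBpin and the same iridium catalyst, F1 passes through its 5,7-bis-O-Bpin form F2 and the 5'-C-borylated bis-O-Bpin form F3, and methanol then gives the 5'-pinacolboryl acetonide F4. Coupling of F4 with 3 under the step 4 conditions (or the palladium variant above) gives the coupled acetonide F5. TFA/H2O/CH2Cl2 at 25 °C removes the acetonide and the route is rejoined at 8.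

Step 5 (hydrogenolysis). Likely failure modes:
- over-reduction of the flavone C2''=C3'' bond;
- hydrogenolytic opening of the benzylic C2–O1 bond;
- catalyst poisoning by the polyphenol.

The fallback is a Lewis-acid debenzylation: BCl3 with pentamethylbenzene as cation scavenger in CH2Cl2 at −78 °C, then MeOH. It sets out from 8 and comes back at 9; it makes no new compound (F0).

**Further compounds**

F1 | step 3 | (2S)-eriodictyol 3',4'-O-isopropylidene ketal | O=C1C[C@@H](c2ccc3c(c2)OC(C)(C)O3)Oc2cc(O)cc(O)c21
F2 | step 3 | (2S)-5,7-bis-O-(pinacolboryl)eriodictyol 3',4'-O-isopropylidene ketal | O=C1C[C@@H](c2ccc3c(c2)OC(C)(C)O3)Oc2cc(OB3OC(C)(C)C(C)(C)O3)cc(OB3OC(C)(C)C(C)(C)O3)c21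
F3 | step 3 | (2S)-5'-(pinacolboryl)-5,7-bis-O-(pinacolboryl)eriodictyol 3',4'-O-isopropylidene ketal | O=C1C[C@@H](c2cc(B3OC(C)(C)C(C)(C)O3)c3OC(C)(C)Oc3c2)Oc2cc(OB3OC(C)(C)C(C)(C)O3)cc(OB3OC(C)(C)C(C)(C)O3)c21
F4 | step 3 | (2S)-5'-(pinacolboryl)eriodictyol 3',4'-O-isopropylidene ketal | O=C1C[C@@H](c2cc(B3OC(C)(C)C(C)(C)O3)c3OC(C)(C)Oc3c2)Oc2cc(O)cc(O)c21
F5 | step 3 | 3',4'-O-isopropylidene ketal of compound 8 | O=C1C[C@@H](c2cc(-c3c(OCc6ccccc6)cc4oc(-c5ccc(OCc6ccccc6)c(OCc6ccccc6)c5)cc(=O)c4c3O)c3OC(C)(C)Oc3c2)Oc2cc(O)cc(O)c21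
F0 | step 4 | none | none
F0 | step 5 | none | none
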